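Its constants were set for the occasion.

If you have to call these two flasks within the hour, count nucleophile before you reach for rates.

- west: electrophile 0.072 M; nucleophile 1.20 equiv; time 2.0 d
- south-east: electrophile 0.072 M; nucleophile 1.60 equiv; time 2.0 d

    electrophile ⇌ dormant form (K1 = 0.94, k1 = 6.0 × 10⁻⁵ s⁻¹)
    nucleophile + acid set free ⇌ protonated nucleophile, settled at all times (K2 = 17000 L mol⁻¹)
    acid set free + target → side product (k3 = 0.0057 L mol⁻¹ s⁻¹)
    electrophile + nucleophile → acid set free + target (k4 = 5.0 × 10⁻⁴ L mol⁻¹ s⁻¹)
    target ⇌ isomer of the product (K5 = 1.4, k5 = 2.6 × 10⁻⁴ s⁻¹)

- part of the electrophile that has reacted at the end, west
- part of the electrophile that has reacted at the end, south-east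
- what raising the equivalents of nucleophile from its lowest to its highest value here does to the part of the electrophile that has reacted (changes below 5 percentage points count as none) (it falls / no change / it rises)

- what has gone from electrophile into another species counts as reacted, even if it can come back
- run time (west): 2.0 d

Start in powers of ten. In west, the constant for binding acid times the charged nucleophile is 1500, or 3.18 powers of ten. Because nearly all of the acid set free then sits on nucleophile, each coupling costs two nucleophiles, one to react and one to take the acid. Nucleophile is the limiting reagent, so by this count coupling comes to about 60.0% of the charge in west and 80.0% in south-east.

The uncoupled rest splits between electrophile and dormant form as one to 0.94, because their relaxation half-life of 0.0648 d is shorter than the 2.0 d run. Dormant form counts as reacted. Divide the uncoupled rest by one plus 0.94 to get the electrophile left, and subtract that from the charge. West comes to 79.4%. That is the two-per-coupling share, an estimate of the part reacted once nucleophile has gone at two per coupling and the rest has split. South-east has a two-per-coupling share of 89.7%. I commit to these, a rise of 10 percentage points, above the 5 points margin.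

The weak link is arrival. Near that share, [nucleophile] halves in ln(2) over twice the coupling constant times [electrophile]. That gives 0.540 d in west and 1.08 d in south-east, which is slower. The run holds 3.70 such half-lives in west and 1.85 in south-east. So I keep west and reforge south-east. Integrating the second-order law with the split held gives a factor of 3.61, so 74.3% coupled and 86.8% reacted.

The forecast gives 79% for west and 87% for south-east, and for the trend, it rises. Its ground: "Each coupling event uses two nucleophiles, one to react and one to trap the acid". Its numbers are close to mine but not the same.

West gives 79.3%, against its two-per-coupling share of 79.4%. South-east gives 87.4%, against 89.7% and the reforged 86.8%. From west to south-east: it rises, by 8.1 points. Take a further flask like west, with 0.300 equiv of nucleophile. The same reckoning gives a two-per-coupling share of 56.2% and a half-life of 0.254 d for [nucleophile], shorter than the 2.0 d run. That flask gives 56.9%. It ends with 43.1% of its charge as electrophile, 40.6% as dormant form, and 3.20% of its own nucleophile charge still free.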